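The readings are calculated with constants of no real substance; scatter was added.

A slow loss lay under a fast one in these flasks, and I wanted its size before reckoning the dawn flask, whose partner (0.0520 M) is charged below its starting material (0.0800 M), which makes partner the limiting reagent.

| flask | starting material | partner | time |
|---|---|---|---|
| summer | 0.0800 M | 0.240 M |  |
| spring | 0.120 M | 0.240 M |  |
| midnight | 0.0800 M | 0.120 M |  |
| dawn | 0.0800 M | 0.0520 M | 9.4 min |

| run | time / min | [starting material] / M |
|---|---|---|
| summer run | 0.42 | 0.06348 |
| summer run | 1.3 | 0.04124 |
| summer run | 2.4 | 0.02535 |
| summer run | 3.8 | 0.01494 |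
| summer run | 5.5 | 0.00799 |
| summer run | 7.3 | 0.00434 |
| summer run | 9.4 | 0.00211 |
| spring run | 0.42 | 0.09508 |
| spring run | 1.3 | 0.06311 |
| spring run | 2.4 | 0.04088 |
| spring run | 3.8 | 0.02525 |
| spring run | 5.5 | 0.01561 |
| spring run | 7.3 | 0.00900 |
| spring run | 9.4 | 0.00533 |
| midnight run | 0.42 | 0.07074 |
| midnight run | 1.3 | 0.05633 |
| midnight run | 2.4 | 0.04371 |
| midnight run | 3.8 | 0.03278 |
| midnight run | 5.5 | 0.02420 |
| midnight run | 7.3 | 0.01799 |
| midnight run | 9.4 | 0.01338 |

(scatter of a reading: 2 × 10⁻⁴ M)

- apparent order in [starting material] of the starting rate, round the charge of the summer run (the rate where two percent of its starting material have turned into target) (one fixed amount of target, the same in the runs compared)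
- apparent order in [partner] of the starting rate, round the charge of the summer run (the rate where two percent of its starting material have turned into target)
- starting material in the dawn run at 9.4 min, as a share of the starting material charged

- Overall: starting material + partner -> target.
- Constant volume, constant temperature.
- An order is taken over about fifteen percent of the charge, up and down.

Write S for starting material, R for partner and t for time. If a paired step has constant k and S can also fall by itself, then −d ln S/dt = kR + g. I read this over the last interval of two runs, taking R as the charged difference plus the mean S:

summer: slope m₁ = 0.343 min⁻¹ at R = 0.163 M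

midnight: slope m₃ = 0.141 min⁻¹ at R = 0.0557 M

k = 1.88 L mol⁻¹ min⁻¹

g = 0.0362 min⁻¹

I call g the idle constant, the fall of ln S per minute extrapolated to zero partner. It is a rough reading, since the last summer reading stands 10.5 noise widths above zero.

Now the dawn flask in slow motion. In the first instants the partner route pulled ln S down at 0.0978 min⁻¹, faster than g. Through the middle S and R fell in pairs, so on that route their difference held at 0.0280 M. That route, taken by itself, brought S to 0.0464 M at 9.4 min, with 0.0184 M of partner left. Its pull was then 0.0346 min⁻¹, level with g. I put the idle loss on top as a factor, which is an approximation: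

ln(share) = −0.545 − 0.340 = −0.885

share = 41.3 %

The forecast gave orders of 1.03 and 0.92 and a dawn share of 51.5 %, above my figure, on the ground that the ratio “is close to constant, so the reaction is nearly first order in each reactant”.

The dawn flask gave 42.1 %, and the orders came out at 1.0 and 1.0, with the target rate at 0.029 M min⁻¹ in the summer run against 0.014 M min⁻¹ in the midnight run.

    starting material + partner → target (1.560 L mol⁻¹ min⁻¹)
    starting material + partner → side product (0.7320 L mol⁻¹ min⁻¹)
    starting material → decomposed substrate (0.02670 min⁻¹)
    2 partner → lost reagent (0.1002 L mol⁻¹ min⁻¹)

With g as I read it, that share comes to a rough estimate of 0.00122 M min⁻¹ for the idle loss from the dawn flask at 9.4 min. In the midnight run, where the target reaches half of the charge at 9.60 min, my reading of g is 25.7 % of the slope read over the last interval.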